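## Retrosynthetic overview

1. The 1,2-dioxane is closed last by a 6-exo peroxy-Michael addition of a tertiary hydroperoxide onto an (E)-2-methyl-enoate; the hydroperoxide comes from cobalt-catalysed hydroperoxysilylation of a 1,1-disubstituted alkene.
2. The C25 diene ester comes from a Negishi coupling (C12–C13 bond) of a bicyclic alkylzinc with a 2-bromo-1,6-dienoate, itself made from 2,3-dibromopropene, allylmagnesium bromide and methyl methacrylate.
3. The bicyclic iodide (rings A and B, C5, C9, C10) comes in one operation from an acyclic (3Z,7E)-trienyl iodide by a catalytic asymmetric proton-initiated bicyclization. The Z olefin encodes the axial C9 side chain, and proton loss gives the ring B alkene.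
4. The Z-trienyl iodide comes from geranylacetone: methyl ketone to alkyne with oxirane trapping, iron-catalysed syn-carbomagnesiation, then iodination.
5. Ring order: rings A and B together, then the 1,2-dioxane.

Assumption: commercial (E)-geranylacetone (≥97% E) is used; labdane-type locants (C5, C7–C13) are used in the comments for the decalin and its side chain.

## Route

Step 1
Reactants: 1 (5E)-6,10-dimethylundeca-5,9-dien-2-one (geranylacetone)
Product: 4 (7E)-8,12-dimethyltrideca-7,11-dien-3-yn-1-ol, via enol phosphate 2 (not isolated), via lithium acetylide 3 (not isolated)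
Conditions: LiN(i-Pr)2 (1.05 equiv), THF, −78 °C; ClP(O)(OEt)2, −78 °C → rt; LiN(i-Pr)2 (2.3 equiv), −78 °C → rt; oxirane, DMPU, 0 °C → rt; aq. NH4Cl
Reagents that add atoms: oxirane, C1CO1; diethyl chlorophosphate, CCOP(=O)(Cl)OCC (its atoms stay only in 2); lithium diisopropylamide, CC(C)N([Li])C(C)C (lithium only in 3)
Why: Kinetic enolization at the methyl group, O-phosphorylation and base-induced elimination (Negishi methyl ketone-to-alkyne conversion) give the alkynyllithium, which opens oxirane by SN2 in the same flask; no stereocentre is formed and the 5E olefin is untouched.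

Step 2
Reactants: 4 (7E)-8,12-dimethyltrideca-7,11-dien-3-yn-1-ol
Product: 6 (3Z,7E)-4,8,12-trimethyltrideca-3,7,11-trien-1-ol, via magnesium chelate 5 (not isolated)
Conditions: MeMgBr (5 equiv), Fe(acac)3 (15 mol%), THF, −78 → 0 °C; aq. NH4Cl
Reagents that add atoms: methylmagnesium bromide, C[Mg]Br
Why: Alkoxide-directed iron-catalysed syn-carbomagnesiation of a homopropargylic alcohol puts methyl on the distal alkyne carbon and magnesium on the proximal one (five-membered chelate), so protonation gives the 3Z trisubstituted olefin that later places the C9 side chain axial.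

Step 3
Reactants: 6 (3Z,7E)-4,8,12-trimethyltrideca-3,7,11-trien-1-ol
Product: 7 (3Z,7E)-1-iodo-4,8,12-trimethyltrideca-3,7,11-triene
Conditions: I2, PPh3, imidazole, CH2Cl2, 0 °C
Reagents that add atoms: iodine, II
Why: Appel iodination of a primary alcohol under neutral conditions leaves the three trisubstituted olefins and their geometry intact.

Step 4
Reactants: 7 (3Z,7E)-1-iodo-4,8,12-trimethyltrideca-3,7,11-triene
Product: 8 (1S,4aR,8aR)-1-(2-iodoethyl)-2,5,5,8a-tetramethyl-1,4,4a,5,6,7,8,8a-octahydronaphthalene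
Conditions: chiral BINOL-derived imidodiphosphorimidate (IDPi) Brønsted acid (5 mol%; the enantiomer that gives the 4aR,8aR series), (CF3)3COH, −20 °C
Reagents that add atoms: none
Why: Proposed new method: the confined chiral acid protonates the terminal isopropylidene group on one face with concerted closure of ring A, which sets C5 and C10 (trans, because the 7E olefin reacts through chair–chair Stork–Eschenmoser folding); the 3Z olefin then closes ring B with its CH2CH2I arm axial at C9, anti to the C10 methyl; the C8 cation has no nucleophile in reach (the primary iodide is inert) and loses the axial C7 proton, since the C9–H is equatorial and not aligned, to give the ring B trisubstituted alkene; the closest known reaction types are the IDPi-catalysed asymmetric cyclization of homofarnesol to the ambroxide skeleton and superacid cyclizations of 2Z-farnesyl derivatives to 9-epi-drim-7-enes.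

Step 5
Reactants: 9 2,3-dibromoprop-1-ene; 10 allylmagnesium bromide
Product: 11 2-bromohexa-1,5-diene
Conditions: Et2O, 0 °C → rt
Reagents that add atoms: none
Why: Allyl Grignard substitution of the allylic bromide (SN2 and SN2' give the same product) leaves the vinyl bromide untouched.

Step 6
Reactants: 11 2-bromohexa-1,5-diene; 12 methyl methacrylate
Product: 13 methyl (2E)-6-bromo-2-methylhepta-2,6-dienoate
Conditions: second-generation Hoveyda–Grubbs catalyst, RuCl2(H2IMes)(=CH-C6H4-2-O-i-Pr) (3 mol%), methyl methacrylate (5 equiv), CH2Cl2, 40 °C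
Reagents that add atoms: none
Why: Olefin cross-metathesis takes place only at the monosubstituted alkene (the 2-bromoalkene is too hindered and electron-poor) and gives the thermodynamically favoured E-trisubstituted enoate.

Step 7
Reactants: 8 (1S,4aR,8aR)-1-(2-iodoethyl)-2,5,5,8a-tetramethyl-1,4,4a,5,6,7,8,8a-octahydronaphthalene; 13 methyl (2E)-6-bromo-2-methylhepta-2,6-dienoate
Product: 15 methyl (2E)-2-methyl-6-methylidene-8-[(1S,4aR,8aR)-2,5,5,8a-tetramethyl-1,4,4a,5,6,7,8,8a-octahydronaphthalen-1-yl]oct-2-enoate, via alkylzinc iodide 14 (not isolated)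
Conditions: Zn dust, LiCl, THF, 40 °C; then 13, Pd(OAc)2 (2 mol%), SPhos (4 mol%), THF, rt
Reagents that add atoms: zinc, [Zn] (stays only in 14)
Why: Zinc insertion into the primary iodide and Negishi sp3–sp2 coupling with the alkenyl bromide tolerate the enoate and both ring and chain olefins; no stereocentre is touched.

Step 8
Reactants: 15 methyl (2E)-2-methyl-6-methylidene-8-[(1S,4aR,8aR)-2,5,5,8a-tetramethyl-1,4,4a,5,6,7,8,8a-octahydronaphthalen-1-yl]oct-2-enoate
Product: 16 methyl (2E,6R)-2,6-dimethyl-8-[(1S,4aR,8aR)-2,5,5,8a-tetramethyl-1,4,4a,5,6,7,8,8a-octahydronaphthalen-1-yl]-6-[(triethylsilyl)peroxy]oct-2-enoate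
Conditions: Co(acac)2 (10 mol%), Et3SiH, O2 (1 atm), ClCH2CH2Cl, rt
Reagents that add atoms: dioxygen, O=O; triethylsilane, CC[SiH](CC)CC
Why: Isayama–Mukaiyama hydroperoxysilylation (cobalt hydride hydrogen-atom transfer, then O2 capture) is Markovnikov and favours the unhindered 1,1-disubstituted alkene over the hindered ring B alkene and the electron-poor enoate (as with limonene); the tertiary radical is planar and remote from the decalin, so C6 forms as both epimers (about 1:1), which are carried on together, 16 being the one needed.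

Step 9
Reactants: 16 methyl (2E,6R)-2,6-dimethyl-8-[(1S,4aR,8aR)-2,5,5,8a-tetramethyl-1,4,4a,5,6,7,8,8a-octahydronaphthalen-1-yl]-6-[(triethylsilyl)peroxy]oct-2-enoate
Product: 18 methyl (2S)-2-[(3S,6S)-6-methyl-6-{2-[(1S,4aR,8aR)-2,5,5,8a-tetramethyl-1,4,4a,5,6,7,8,8a-octahydronaphthalen-1-yl]ethyl}-1,2-dioxan-3-yl]propanoate, via hydroperoxide 17 (not isolated)
Conditions: HCl (cat.), MeOH, 0 °C; then Et2NH, CF3CH2OH, rt; preparative HPLC
Reagents that add atoms: none
Why: Methanolysis frees the hydroperoxide, which closes by 6-exo intramolecular peroxy-Michael addition through a chair with the enoate equatorial; C2 is set by protonation of the ester enolate anti to the ring CH2 (A(1,3) model, which predicts the 2S,3S pairing), while C3 relative to C6 is only weakly biased, so 18 is one of the main diastereomers and is isolated by HPLC (the C6 descriptor changes from R in 17 to S in 18 only through CIP priorities).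

## Compound list

1 | (5E)-6,10-dimethylundeca-5,9-dien-2-one (geranylacetone) | CC(=O)CC/C=C(\C)CCC=C(C)C | starting material
2 | diethyl (5E)-6,10-dimethylundeca-1,5,9-trien-2-yl phosphate | C=C(CC/C=C(\C)CCC=C(C)C)OP(=O)(OCC)OCC | intermediate
3 | lithium (5E)-6,10-dimethylundeca-5,9-dien-1-yn-1-ide | [Li]C#CCC/C=C(\C)CCC=C(C)C | intermediate
4 | (7E)-8,12-dimethyltrideca-7,11-dien-3-yn-1-ol | OCCC#CCC/C=C(\C)CCC=C(C)C | intermediate
5 | cyclic alkenylmagnesium alkoxide of 6 (C3–Mg–O1 chelate, Mg cis to the new C4 methyl) | C/C(CC/C=C(\C)CCC=C(C)C)=C1/CCO[Mg]1 | intermediate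
6 | (3Z,7E)-4,8,12-trimethyltrideca-3,7,11-trien-1-ol | OCC/C=C(/C)CC/C=C(\C)CCC=C(C)C | intermediate
7 | (3Z,7E)-1-iodo-4,8,12-trimethyltrideca-3,7,11-triene | ICC/C=C(/C)CC/C=C(\C)CCC=C(C)C | intermediate
8 | (1S,4aR,8aR)-1-(2-iodoethyl)-2,5,5,8a-tetramethyl-1,4,4a,5,6,7,8,8a-octahydronaphthalene | ICC[C@H]1C(C)=CC[C@@H]2C(C)(C)CCC[C@]21C | intermediate
9 | 2,3-dibromoprop-1-ene | C=C(Br)CBr | starting material
10 | allylmagnesium bromide | C=CC[Mg]Br | starting material
11 | 2-bromohexa-1,5-diene | C=CCCC(Br)=C | intermediate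
12 | methyl methacrylate | C=C(C)C(=O)OC | starting material
13 | methyl (2E)-6-bromo-2-methylhepta-2,6-dienoate | COC(=O)/C(C)=C/CCC(Br)=C | intermediate
14 | {2-[(1S,4aR,8aR)-2,5,5,8a-tetramethyl-1,4,4a,5,6,7,8,8a-octahydronaphthalen-1-yl]ethyl}zinc iodide | I[Zn]CC[C@H]1C(C)=CC[C@@H]2C(C)(C)CCC[C@]21C | intermediate
15 | methyl (2E)-2-methyl-6-methylidene-8-[(1S,4aR,8aR)-2,5,5,8a-tetramethyl-1,4,4a,5,6,7,8,8a-octahydronaphthalen-1-yl]oct-2-enoate | COC(=O)/C(C)=C/CCC(=C)CC[C@H]1C(C)=CC[C@@H]2C(C)(C)CCC[C@]21C | intermediate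
16 | methyl (2E,6R)-2,6-dimethyl-8-[(1S,4aR,8aR)-2,5,5,8a-tetramethyl-1,4,4a,5,6,7,8,8a-octahydronaphthalen-1-yl]-6-[(triethylsilyl)peroxy]oct-2-enoate (formed together with its 6S epimer) | COC(=O)/C(C)=C/CC[C@](C)(CC[C@H]1C(C)=CC[C@@H]2C(C)(C)CCC[C@]21C)OO[Si](CC)(CC)CC | intermediate
17 | methyl (2E,6R)-6-hydroperoxy-2,6-dimethyl-8-[(1S,4aR,8aR)-2,5,5,8a-tetramethyl-1,4,4a,5,6,7,8,8a-octahydronaphthalen-1-yl]oct-2-enoate | COC(=O)/C(C)=C/CC[C@](C)(CC[C@H]1C(C)=CC[C@@H]2C(C)(C)CCC[C@]21C)OO | intermediate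
18 | methyl (2S)-2-[(3S,6S)-6-methyl-6-{2-[(1S,4aR,8aR)-2,5,5,8a-tetramethyl-1,4,4a,5,6,7,8,8a-octahydronaphthalen-1-yl]ethyl}-1,2-dioxan-3-yl]propanoate | COC(=O)[C@@H](C)[C@@H]1CC[C@](C)(CC[C@H]2C(C)=CC[C@@H]3C(C)(C)CCC[C@]32C)OO1 | target

## Step count and risks

Total step count: 9. Longest linear sequence: 7 steps (steps 1, 2, 3, 4, 7, 8, 9).

**Step 4 (key bicyclization).** Risks are incomplete cyclization, an exocyclic alkene instead of the ring B alkene, or a low enantiomer ratio with a non-hydroxyl terminator. The fallback sets out from alcohol 6 and comes back at iodide 8. Alcohol 6 is cyclized with the same chiral IDPi acid in (CF3)3COH; the hydroxyl group now captures the C8 cation (the best-precedented termination), three rings form at once, and the product is the tricyclic ether (3aS,5aR,9aR,9bR)-3a,6,6,9a-tetramethyldodecahydronaphtho[2,1-b]furan F1. Acetolytic E1 opening of its tertiary C–O bond (Ac2O, cat. BF3·OEt2, CH2Cl2, −20 °C) gives 2-[(1S,4aR,8aR)-2,5,5,8a-tetramethyl-1,4,4a,5,6,7,8,8a-octahydronaphthalen-1-yl]ethyl acetate F2. Methanolysis (K2CO3, MeOH) gives 2-[(1S,4aR,8aR)-2,5,5,8a-tetramethyl-1,4,4a,5,6,7,8,8a-octahydronaphthalen-1-yl]ethan-1-ol F3, and I2, PPh3, imidazole gives 8. This fallback secures the enantioselective cyclization but not the alkene regiochemistry, since the opening passes through the same C8 cation.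

**Step 8 (hydroperoxysilylation).** The risk is competing hydrogen-atom transfer to the ring B alkene. The fallback sets out from iodide 8 and comes back at hydroperoxide 17. A Barbier coupling of 8 with commercial hex-5-en-2-one (SmI2, HMPA, THF, rt) gives the tertiary alcohol 3-methyl-1-[(1S,4aR,8aR)-2,5,5,8a-tetramethyl-1,4,4a,5,6,7,8,8a-octahydronaphthalen-1-yl]hept-6-en-3-ol F4 as both C3 epimers. Cross-metathesis with 12 (second-generation Hoveyda–Grubbs catalyst as in step 6) gives methyl (2E)-6-hydroxy-2,6-dimethyl-8-[(1S,4aR,8aR)-2,5,5,8a-tetramethyl-1,4,4a,5,6,7,8,8a-octahydronaphthalen-1-yl]oct-2-enoate F5. SN1 perhydrolysis of the tertiary alcohol (50% H2O2, cat. H2SO4, Et2O, 0 °C) gives 17 with its C6 epimer, which is closed with Et2NH in CF3CH2OH as in step 9. The acidic peroxide step is itself a risk for the ring B alkene.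

**Step 9 (ring closure).** The risk is an unworkable diastereomer mixture or base-induced peroxide fragmentation. The fallback sets out from bromodiene 11 and zinc reagent 14 and comes back at 18. Selective ozonolysis of the monosubstituted alkene of 11 with acidic methanol work-up (O3, MeOH/CH2Cl2, −78 °C; TsOH; Me2S) gives 2-bromo-5,5-dimethoxypent-1-ene F6. Negishi coupling with 14 (Pd(OAc)2, SPhos, THF) gives (1S,4aR,8aR)-1-(6,6-dimethoxy-3-methylidenehexyl)-2,5,5,8a-tetramethyl-1,4,4a,5,6,7,8,8a-octahydronaphthalene F7. Co(acac)2, Et3SiH, O2 gives triethyl({(3S)-6,6-dimethoxy-3-methyl-1-[(1S,4aR,8aR)-2,5,5,8a-tetramethyl-1,4,4a,5,6,7,8,8a-octahydronaphthalen-1-yl]hexan-3-yl}peroxy)silane F8 with its C3 epimer. HCl in MeOH removes silicon and closes the hydroperoxide onto the acetal to give the cyclic peroxyacetal (6S)-3-methoxy-6-methyl-6-{2-[(1S,4aR,8aR)-2,5,5,8a-tetramethyl-1,4,4a,5,6,7,8,8a-octahydronaphthalen-1-yl]ethyl}-1,2-dioxane F9. TiCl4 in CH2Cl2 at −78 °C ionizes F9 to the peroxycarbenium ion, which is trapped by 1-methoxy-1-(trimethylsilyloxy)prop-1-ene to form the C3–C2 bond and give 18 after HPLC. This avoids the base-mediated step but does not improve control at C6.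

## Further compounds

F1 | step 4 | (3aS,5aR,9aR,9bR)-3a,6,6,9a-tetramethyldodecahydronaphtho[2,1-b]furan | O1CC[C@H]2[C@]1(C)CC[C@@H]3C(C)(C)CCC[C@@]23C
F2 | step 4 | 2-[(1S,4aR,8aR)-2,5,5,8a-tetramethyl-1,4,4a,5,6,7,8,8a-octahydronaphthalen-1-yl]ethyl acetate | CC(=O)OCC[C@H]1C(C)=CC[C@@H]2C(C)(C)CCC[C@]21C
F3 | step 4 | 2-[(1S,4aR,8aR)-2,5,5,8a-tetramethyl-1,4,4a,5,6,7,8,8a-octahydronaphthalen-1-yl]ethan-1-ol | OCC[C@H]1C(C)=CC[C@@H]2C(C)(C)CCC[C@]21C
F4 | step 8 | 3-methyl-1-[(1S,4aR,8aR)-2,5,5,8a-tetramethyl-1,4,4a,5,6,7,8,8a-octahydronaphthalen-1-yl]hept-6-en-3-ol (both C3 epimers) | C=CCCC(C)(O)CC[C@H]1C(C)=CC[C@@H]2C(C)(C)CCC[C@]21C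
F5 | step 8 | methyl (2E)-6-hydroxy-2,6-dimethyl-8-[(1S,4aR,8aR)-2,5,5,8a-tetramethyl-1,4,4a,5,6,7,8,8a-octahydronaphthalen-1-yl]oct-2-enoate (both C6 epimers) | COC(=O)/C(C)=C/CCC(C)(O)CC[C@H]1C(C)=CC[C@@H]2C(C)(C)CCC[C@]21C
F6 | step 9 | 2-bromo-5,5-dimethoxypent-1-ene | C=C(Br)CCC(OC)OC
F7 | step 9 | (1S,4aR,8aR)-1-(6,6-dimethoxy-3-methylidenehexyl)-2,5,5,8a-tetramethyl-1,4,4a,5,6,7,8,8a-octahydronaphthalene | COC(OC)CCC(=C)CC[C@H]1C(C)=CC[C@@H]2C(C)(C)CCC[C@]21C
F8 | step 9 | triethyl({(3S)-6,6-dimethoxy-3-methyl-1-[(1S,4aR,8aR)-2,5,5,8a-tetramethyl-1,4,4a,5,6,7,8,8a-octahydronaphthalen-1-yl]hexan-3-yl}peroxy)silane | COC(OC)CC[C@](C)(CC[C@H]1C(C)=CC[C@@H]2C(C)(C)CCC[C@]21C)OO[Si](CC)(CC)CC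
F9 | step 9 | (6S)-3-methoxy-6-methyl-6-{2-[(1S,4aR,8aR)-2,5,5,8a-tetramethyl-1,4,4a,5,6,7,8,8a-octahydronaphthalen-1-yl]ethyl}-1,2-dioxane (both C3 anomers) | COC1CC[C@](C)(CC[C@H]2C(C)=CC[C@@H]3C(C)(C)CCC[C@]32C)OO1
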